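The route rests on cutting the C4–C5 bond of ring A. Ring B comes from a 4,4-disubstituted cyclohexa-2,5-dienone whose only sp3 ring carbon is C10 (carrying C20 and the C1–C3 tether), so C5 and C9 are enantiotopic β-carbons. A chiral primary amine turns the terminal α-methyl aldehyde into an enamine whose carbon C4 adds to C5. This one operation closes ring A cis-fused, sets C4, C5 and C10, and leaves the C7 ketone with the C8=C9 enone for C17 and the side chain. The cyclisation substrate is racemic 2-methyl-5-(1-methyl-4-oxocyclohexa-2,5-dien-1-yl)pentanal, made in four steps from 2,6-dimethylhept-5-enal and methyl vinyl ketone.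

Key step: step 5

Atom labels follow labdane numbering: C4 bears the ester and a methyl, C5/C10 are the ring-fusion carbons, C20 is the angular methyl, C9 bears the side chain (C11–C16), C8 bears the exocyclic CH2 (C17).
Remark on the chemistry: compound 8 has a stereocentre at the aldehyde α-carbon and is a racemate, not an achiral compound; the enamine erases this centre, so both enantiomers of 8 feed the same product, and the element that is desymmetrised is C10 of the dienone.
Remark on the chemistry: in the chair through which ring A closes, the new C4–C5 bond is axial on ring B, so on ring A the C10–C9 bond is axial and C20 equatorial; the C4 epimer of the target (formyl cis to C20) therefore comes from the arrangement with the enamine arm equatorial and the C4 methyl axial, not from the opposite arrangement.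
Assumption: which pseudoenantiomer of the amine catalyst gives (1S,4aR,8aS)-9 has to be found by experiment; the route is written for that pseudoenantiomer. The C7 configuration of 22 and 23 does not matter (C7 ends as CH2); both are carried as epimer mixtures.
Abbreviation: "bis-TBS side chain" = (3E)-5-(tert-butyldimethylsilyloxy)-3-[(tert-butyldimethylsilyloxy)methyl]pent-3-en-1-yl.

Step 1
Reactants: 1 2,6-dimethylhept-5-enal (racemic); 2 methyl vinyl ketone
Product: 4 4-methyl-4-(4-methylpent-3-en-1-yl)cyclohex-2-en-1-one (racemic), via keto-aldehyde Michael adduct 3 (not isolated)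
Conditions: KOH (0.15 equiv), EtOH, 0 °C → rt, then 70 °C
Reagents that add atoms: none
Why: Robinson annulation: the enolate of the α-branched aldehyde adds to the enone (Michael) and the methyl ketone then condenses onto the non-enolisable aldehyde (aldol condensation), which should give the 4,4-disubstituted cyclohexenone with the former aldehyde α-carbon as the quaternary centre (future C10).

Step 2
Reactants: 4 4-methyl-4-(4-methylpent-3-en-1-yl)cyclohex-2-en-1-one
Product: 6 4-methyl-4-(4-methylpent-3-en-1-yl)cyclohexa-2,5-dien-1-one (achiral), via trimethylsilyl dienol ether 5 (not isolated)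
Conditions: LDA, THF, −78 °C; TMSCl; then Pd(OAc)2 (10 mol%), O2, DMSO, rt
Reagents that add atoms: none
Why: Saegusa–Ito dehydrogenation: kinetic α′-deprotonation gives the cross-conjugated silyl dienol ether and Pd(II) converts it into the second ring alkene; the isolated trisubstituted alkene should not interfere.

Step 3
Reactants: 6 4-methyl-4-(4-methylpent-3-en-1-yl)cyclohexa-2,5-dien-1-one
Product: 7 (2E)-2-methyl-5-(1-methyl-4-oxocyclohexa-2,5-dien-1-yl)pent-2-enal
Conditions: SeO2 (1.2 equiv), 1,4-dioxane, 80 °C
Reagents that add atoms: selenium dioxide O=[Se]=O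
Why: Riley allylic oxidation (ene reaction, then [2,3]-shift) takes the (E)-methyl of the gem-dimethyl alkene to the (E)-enal, while the dienone, which has neither enolisable nor allylic C–H, should stay untouched.

Step 4
Reactants: 7 (2E)-2-methyl-5-(1-methyl-4-oxocyclohexa-2,5-dien-1-yl)pent-2-enal
Product: 8 2-methyl-5-(1-methyl-4-oxocyclohexa-2,5-dien-1-yl)pentanal (racemic)
Conditions: Hantzsch ester (1.2 equiv), Bn2NH2+ CF3CO2− (10 mol%), THF, rt
Reagents that add atoms: none
Why: Iminium-catalysed transfer hydrogenation: only the aldehyde condenses with the secondary ammonium salt, so the dihydropyridine delivers hydride to the enal β-carbon and the cross-conjugated dienone is spared; the new α-centre forms as a racemate, which the next step erases.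

Step 5
Reactants: 8 2-methyl-5-(1-methyl-4-oxocyclohexa-2,5-dien-1-yl)pentanal (racemic)
Product: 9 (1S,4aR,8aS)-1,4a-dimethyl-7-oxo-1,2,3,4,4a,7,8,8a-octahydronaphthalene-1-carbaldehyde (cis-fused; formyl, C20 and H-5 on one face)
Conditions: 9-amino-9-deoxy-epi-quinidine or 9-amino-9-deoxy-epi-quinine (20 mol%, pseudoenantiomer giving the drawn configuration), TFA (40 mol%), PhMe, 25 → 40 °C
Reagents that add atoms: none
Why: Proposed new method: the primary amine condenses with the racemic α-methyl aldehyde to an enamine, which erases the α-stereocentre so that both enantiomers of 8 converge, and the enamine carbon C4 adds to one of the two enantiotopic β-carbons (C5, not C9) of the acid-activated dienone before hydrolysis releases 9 and the catalyst. The closest known reaction type is the amine-catalysed desymmetrising intramolecular Michael addition of α-unbranched aldehydes to 4,4-disubstituted cyclohexadienones, and primary-amine enamines are the established way to make α-branched aldehydes add to Michael acceptors with formation of a quaternary carbon. Ring A closes 6-exo-trig (the C5=C6 bond is exocyclic to the new ring) through a chair in which the forming C4–C5 bond is axial on ring B, the C10–C9 bond axial and C20 equatorial on ring A. C10 and C5 are set together by the catalyst's choice of enone arm, and since the three-carbon tether on C10 reaches C5 only on its own face the fusion must be cis (H-5 syn to C20). C4 is set by the enamine face: the needed epimer (formyl cis to C20) forms when the methyl group sits axial over ring B and the bulky CH–N(catalyst) arm points outward in the equatorial position, which the size of the cinchona unit should favour but which is the uncertain element. The selectivities required are arm choice and C4 face choice only, because chemoselectivity is built into the substrate: once C4 is quaternary, 9 cannot form an enamine again, and no other ring size is within reach of the tether.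

Step 6
Reactants: 9 (1S,4aR,8aS)-1,4a-dimethyl-7-oxo-1,2,3,4,4a,7,8,8a-octahydronaphthalene-1-carbaldehyde
Product: 11 methyl (1S,4aR,8aS)-1,4a-dimethyl-7-oxo-1,2,3,4,4a,7,8,8a-octahydronaphthalene-1-carboxylate, via keto-acid 10 (not isolated)
Conditions: NaClO2, NaH2PO4, 2-methylbut-2-ene, t-BuOH/H2O, 0 °C → rt; then TMSCHN2, PhMe/MeOH, 0 °C
Reagents that add atoms: sodium chlorite [Na+].[O-]Cl=O; trimethylsilyldiazomethane C[Si](C)(C)C=[N+]=[N-]
Why: Pinnick oxidation and diazoalkane esterification act at the neopentyl formyl group without any base strong enough to trigger retro-Michael opening, and no stereocentre is involved.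

Step 7
Reactants: 11 methyl (1S,4aR,8aS)-1,4a-dimethyl-7-oxo-1,2,3,4,4a,7,8,8a-octahydronaphthalene-1-carboxylate
Product: 12 methyl (1S,4aR,5S,8aS)-5-ethenyl-1,4a-dimethyl-7-(triethylsilyloxy)-1,2,3,4,4a,5,8,8a-octahydronaphthalene-1-carboxylate
Conditions: CH2=CHMgBr, CuBr·SMe2 (20 mol%), TESCl, HMPA, THF, −78 → −40 °C; Et3N
Reagents that add atoms: vinylmagnesium bromide C=C[Mg]Br; chlorotriethylsilane CC[Si](Cl)(CC)CC
Why: Copper-catalysed, silyl-chloride-accelerated conjugate addition of a vinyl Grignard reagent with in situ O-silylation, which stores the C7/C8 enolate regiochemistry; the vinyl group should enter C9 on the convex face of the cis-fused bicycle (the face of C20 and H-5), because C4 and its methyl group lie under ring B, and this sets C9 with C11 cis to C20.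

Step 8
Reactants: 13 but-2-yne-1,4-diol
Product: 15 (2Z)-2-iodobut-2-ene-1,4-diol, via cyclic alkenylaluminate 14 (not isolated)
Conditions: Red-Al, THF, 0 °C → rt; then I2, −78 → 0 °C
Reagents that add atoms: iodine II
Why: Hydroxyl-directed trans-hydroalumination of the propargylic alcohol followed by iodinolysis of the C–Al bond with retention, which places iodine cis to the CH2OH on the CH carbon and the two CH2OH groups trans.

Step 9
Reactants: 15 (2Z)-2-iodobut-2-ene-1,4-diol
Product: 16 (2Z)-1,4-bis(tert-butyldimethylsilyloxy)-2-iodobut-2-ene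
Conditions: TBSCl, imidazole, DMF, rt
Reagents that add atoms: tert-butyldimethylsilyl chloride CC(C)(C)[Si](C)(C)Cl
Why: Imidazole-mediated silylation of both primary hydroxyls; the silyl ethers should survive the coupling, Mannich, hydride and palladium steps and leave together at the end.

Step 10
Reactants: 12 methyl (1S,4aR,5S,8aS)-5-ethenyl-1,4a-dimethyl-7-(triethylsilyloxy)-1,2,3,4,4a,5,8,8a-octahydronaphthalene-1-carboxylate; 16 (2Z)-1,4-bis(tert-butyldimethylsilyloxy)-2-iodobut-2-ene
Product: 18 methyl (1S,4aR,5S,8aS)-5-(bis-TBS side chain)-1,4a-dimethyl-7-(triethylsilyloxy)-1,2,3,4,4a,5,8,8a-octahydronaphthalene-1-carboxylate, via B-alkyl-9-BBN borane 17 (not isolated)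
Conditions: 9-BBN, THF, rt; then 16, PdCl2(dppf) (5 mol%), AsPh3, K3PO4, DMF, rt
Reagents that add atoms: none
Why: Anti-Markovnikov hydroboration of the only terminal alkene present (the trisubstituted silyl enol ether and the ester do not react with 9-BBN at room temperature) and B-alkyl Suzuki–Miyaura coupling, which keeps the geometry of 16 and so gives the (3E) side chain with C12 cis to C15; the mild phosphate base should leave the triethylsilyl enol ether intact.

Step 11
Reactants: 18 methyl (1S,4aR,5S,8aS)-5-(bis-TBS side chain)-1,4a-dimethyl-7-(triethylsilyloxy)-1,2,3,4,4a,5,8,8a-octahydronaphthalene-1-carboxylate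
Product: 21 methyl (1S,4aR,5R,8aS)-5-(bis-TBS side chain)-1,4a-dimethyl-6-methylidene-7-oxodecahydronaphthalene-1-carboxylate, via Mannich base 19 (not isolated), via methiodide 20 (not isolated)
Conditions: Me2N+=CH2 I−, CH2Cl2, rt; MeI; then NaHCO3 (aq), CH2Cl2
Reagents that add atoms: Eschenmoser's salt C=[N+](C)C.[I-]
Why: Mannich reaction of the silyl enol ether at C8 (regiochemistry fixed in step 7), N-methylation and E1cB elimination should give the α-methylene ketone (C17 installed); bicarbonate is mild enough to avoid migration of the exocyclic alkene, and C9 is not acidic in this enone (the descriptor at C9 changes only because the CIP priorities change).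

Step 12
Reactants: 21 methyl (1S,4aR,5R,8aS)-5-(bis-TBS side chain)-1,4a-dimethyl-6-methylidene-7-oxodecahydronaphthalene-1-carboxylate
Product: 22 methyl (1S,4aR,5R,8aS)-5-(bis-TBS side chain)-7-hydroxy-1,4a-dimethyl-6-methylidenedecahydronaphthalene-1-carboxylate (C7 epimer mixture)
Conditions: NaBH4, CeCl3·7H2O, MeOH, −40 → 0 °C
Reagents that add atoms: none
Why: Luche reduction: cerium-mediated 1,2-hydride addition to the α-methylene ketone should give the allylic alcohol without conjugate reduction; the C7 configuration is irrelevant.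

Step 13
Reactants: 22 methyl (1S,4aR,5R,8aS)-5-(bis-TBS side chain)-7-hydroxy-1,4a-dimethyl-6-methylidenedecahydronaphthalene-1-carboxylate
Product: 23 methyl (1S,4aR,5R,8aS)-5-(bis-TBS side chain)-7-(methoxycarbonyloxy)-1,4a-dimethyl-6-methylidenedecahydronaphthalene-1-carboxylate (C7 epimer mixture)
Conditions: ClCO2Me, pyridine, DMAP (cat.), CH2Cl2, 0 °C
Reagents that add atoms: methyl chloroformate COC(=O)Cl
Why: Acylation of the secondary allylic alcohol with a chloroformate provides the leaving group needed for palladium ionisation.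

Step 14
Reactants: 23 methyl (1S,4aR,5R,8aS)-5-(bis-TBS side chain)-7-(methoxycarbonyloxy)-1,4a-dimethyl-6-methylidenedecahydronaphthalene-1-carboxylate
Product: 24 methyl (1S,4aR,5S,8aS)-5-(bis-TBS side chain)-1,4a-dimethyl-6-methylidenedecahydronaphthalene-1-carboxylate
Conditions: Pd2(dba)3·CHCl3 (5 mol%), n-Bu3P (20 mol%), HCO2H, Et3N, THF, rt → 45 °C
Reagents that add atoms: none
Why: Tsuji-type palladium–formate hydrogenolysis: ionisation gives the π-allyl complex spanning C7–C8–C17, the formate ligand loses CO2, and the resulting Pd–H delivers hydride to the more substituted terminus C7 under n-Bu3P control, which should leave the exocyclic C8=C17 alkene and a C7 methylene; both C7 epimers converge, and the allylic silyl ethers do not ionise.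

Step 15
Reactants: 24 methyl (1S,4aR,5S,8aS)-5-(bis-TBS side chain)-1,4a-dimethyl-6-methylidenedecahydronaphthalene-1-carboxylate
Product: 25 methyl (1S,4aR,5S,8aS)-5-[(3E)-5-hydroxy-3-(hydroxymethyl)pent-3-en-1-yl]-1,4a-dimethyl-6-methylidenedecahydronaphthalene-1-carboxylate (CNP0282002.1)
Conditions: HF·pyridine, pyridine, THF, 0 °C → rt
Reagents that add atoms: none
Why: Fluoride cleavage of both silyl ethers under buffered conditions that should leave the exocyclic alkene, the allylic diol and the hindered methyl ester untouched.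

Compound list
1 | 2,6-dimethylhept-5-enal (racemic) | CC(C)=CCCC(C)C=O | starting material
2 | methyl vinyl ketone (but-3-en-2-one) | CC(=O)C=C | starting material
3 | 2-methyl-2-(4-methylpent-3-en-1-yl)-5-oxohexanal (racemic) | CC(=O)CCC(C)(C=O)CCC=C(C)C | intermediate
4 | 4-methyl-4-(4-methylpent-3-en-1-yl)cyclohex-2-en-1-one (racemic) | CC(C)=CCCC1(C)C=CC(=O)CC1 | intermediate
5 | trimethyl{[4-methyl-4-(4-methylpent-3-en-1-yl)cyclohexa-1,5-dien-1-yl]oxy}silane (racemic) | C[Si](C)(C)OC1=CCC(C)(CCC=C(C)C)C=C1 | intermediate
6 | 4-methyl-4-(4-methylpent-3-en-1-yl)cyclohexa-2,5-dien-1-one (achiral) | CC(C)=CCCC1(C)C=CC(=O)C=C1 | intermediate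
7 | (2E)-2-methyl-5-(1-methyl-4-oxocyclohexa-2,5-dien-1-yl)pent-2-enal | O=C/C(C)=C/CCC1(C)C=CC(=O)C=C1 | intermediate
8 | 2-methyl-5-(1-methyl-4-oxocyclohexa-2,5-dien-1-yl)pentanal (racemic) | O=CC(C)CCCC1(C)C=CC(=O)C=C1 | intermediate
9 | (1S,4aR,8aS)-1,4a-dimethyl-7-oxo-1,2,3,4,4a,7,8,8a-octahydronaphthalene-1-carbaldehyde | O=C1C[C@H]2[C@](C)(CCC[C@]2(C)C=O)C=C1 | intermediate
10 | (1S,4aR,8aS)-1,4a-dimethyl-7-oxo-1,2,3,4,4a,7,8,8a-octahydronaphthalene-1-carboxylic acid | O=C1C[C@H]2[C@](C)(CCC[C@]2(C)C(=O)O)C=C1 | intermediate
11 | methyl (1S,4aR,8aS)-1,4a-dimethyl-7-oxo-1,2,3,4,4a,7,8,8a-octahydronaphthalene-1-carboxylate | O=C1C[C@H]2[C@](C)(CCC[C@]2(C)C(=O)OC)C=C1 | intermediate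
12 | methyl (1S,4aR,5S,8aS)-5-ethenyl-1,4a-dimethyl-7-(triethylsilyloxy)-1,2,3,4,4a,5,8,8a-octahydronaphthalene-1-carboxylate | C1=C(O[Si](CC)(CC)CC)C[C@H]2[C@](C)(CCC[C@]2(C)C(=O)OC)[C@H]1C=C | intermediate
13 | but-2-yne-1,4-diol | OCC#CCO | starting material
14 | disodium cyclic alkenylaluminate of 13 (vinyl C–Al and ring O–Al on one aluminium carrying two 2-methoxyethoxy groups; second alkoxide on a hydridoaluminate) | [Na+].[Na+].COCCO[Al-]1(OCCOC)OCC=C1CO[AlH-](OCCOC)OCCOC | intermediate
15 | (2Z)-2-iodobut-2-ene-1,4-diol | OC/C=C(I)/CO | intermediate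
16 | (2Z)-1,4-bis(tert-butyldimethylsilyloxy)-2-iodobut-2-ene | CC(C)(C)[Si](C)(C)OC/C=C(I)/CO[Si](C)(C)C(C)(C)C | intermediate
17 | methyl (1S,4aR,5S,8aS)-5-[2-(9-borabicyclo[3.3.1]nonan-9-yl)ethyl]-1,4a-dimethyl-7-(triethylsilyloxy)-1,2,3,4,4a,5,8,8a-octahydronaphthalene-1-carboxylate | C1=C(O[Si](CC)(CC)CC)C[C@H]2[C@](C)(CCC[C@]2(C)C(=O)OC)[C@H]1CCB3C4CCCC3CCC4 | intermediate
18 | methyl (1S,4aR,5S,8aS)-5-{(3E)-5-(tert-butyldimethylsilyloxy)-3-[(tert-butyldimethylsilyloxy)methyl]pent-3-en-1-yl}-1,4a-dimethyl-7-(triethylsilyloxy)-1,2,3,4,4a,5,8,8a-octahydronaphthalene-1-carboxylate | C1=C(O[Si](CC)(CC)CC)C[C@H]2[C@](C)(CCC[C@]2(C)C(=O)OC)[C@H]1CC/C(=C\CO[Si](C)(C)C(C)(C)C)CO[Si](C)(C)C(C)(C)C | intermediate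
19 | methyl (1S,4aR,5S,8aS)-5-(bis-TBS side chain)-6-[(dimethylamino)methyl]-1,4a-dimethyl-7-oxodecahydronaphthalene-1-carboxylate (C6 epimers) | CN(C)CC1C(=O)C[C@H]2[C@](C)(CCC[C@]2(C)C(=O)OC)[C@H]1CC/C(=C\CO[Si](C)(C)C(C)(C)C)CO[Si](C)(C)C(C)(C)C | intermediate
20 | trimethylammonium iodide (methiodide) of 19 | C[N+](C)(C)CC1C(=O)C[C@H]2[C@](C)(CCC[C@]2(C)C(=O)OC)[C@H]1CC/C(=C\CO[Si](C)(C)C(C)(C)C)CO[Si](C)(C)C(C)(C)C.[I-] | intermediate
21 | methyl (1S,4aR,5R,8aS)-5-(bis-TBS side chain)-1,4a-dimethyl-6-methylidene-7-oxodecahydronaphthalene-1-carboxylate | C=C1C(=O)C[C@H]2[C@](C)(CCC[C@]2(C)C(=O)OC)[C@H]1CC/C(=C\CO[Si](C)(C)C(C)(C)C)CO[Si](C)(C)C(C)(C)C | intermediate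
22 | methyl (1S,4aR,5R,8aS)-5-(bis-TBS side chain)-7-hydroxy-1,4a-dimethyl-6-methylidenedecahydronaphthalene-1-carboxylate (C7 epimers) | C=C1C(O)C[C@H]2[C@](C)(CCC[C@]2(C)C(=O)OC)[C@H]1CC/C(=C\CO[Si](C)(C)C(C)(C)C)CO[Si](C)(C)C(C)(C)C | intermediate
23 | methyl (1S,4aR,5R,8aS)-5-(bis-TBS side chain)-7-(methoxycarbonyloxy)-1,4a-dimethyl-6-methylidenedecahydronaphthalene-1-carboxylate (C7 epimers) | C=C1C(OC(=O)OC)C[C@H]2[C@](C)(CCC[C@]2(C)C(=O)OC)[C@H]1CC/C(=C\CO[Si](C)(C)C(C)(C)C)CO[Si](C)(C)C(C)(C)C | intermediate
24 | methyl (1S,4aR,5S,8aS)-5-(bis-TBS side chain)-1,4a-dimethyl-6-methylidenedecahydronaphthalene-1-carboxylate | C=C1CC[C@H]2[C@](C)(CCC[C@]2(C)C(=O)OC)[C@H]1CC/C(=C\CO[Si](C)(C)C(C)(C)C)CO[Si](C)(C)C(C)(C)C | intermediate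
25 | methyl (1S,4aR,5S,8aS)-5-[(3E)-5-hydroxy-3-(hydroxymethyl)pent-3-en-1-yl]-1,4a-dimethyl-6-methylidenedecahydronaphthalene-1-carboxylate | C=C1CC[C@H]2[C@](C)(CCC[C@]2(C)C(=O)OC)[C@H]1CC/C(=C\CO)CO | target

Total step count: 15. Longest linear sequence: 13 steps (steps 1–7 and 10–15); steps 8–9 make the coupling partner.

Steps most likely to fail

Step 5. The enamine of the α-branched aldehyde may form slowly, the catalyst may discriminate the two enone arms poorly, or the enamine may attack with the other face, so that low enantiomeric purity or the C4 epimer results. The fallback uses known chemistry, racemic closure and classical resolution; it sets out from 8 and returns at 10. Ring closure with an achiral secondary amine (pyrrolidine, AcOH, PhMe, then aqueous hydrolysis; a Stork-type enamine Michael addition of an α-branched aldehyde) should give the racemic cis-fused keto-aldehyde F1, from which the epimer with formyl cis to C20 is separated by chromatography. Pinnick oxidation should give the racemic keto-acid F2. Crystallisation with 1-phenylethylamine, whichever enantiomer forms the less soluble salt with the wanted acid, should give the diastereomerically pure 1-phenylethylammonium salt of 10, F3. Acidification liberates 10, which is esterified as in step 6.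

Step 7. Transfer of the vinyl group to C9, which is flanked by the quaternary C10, may stall, so that 1,2-addition to the ketone, enolisation or incomplete O-silylation take over; attack on the concave face would give the C9 epimer. The fallback changes the mechanism; it sets out from 11 and returns at 12. Nickel-catalysed reductive conjugate addition of vinyl bromide in the presence of chlorotriethylsilane (NiCl2·dme, neocuproine, Mn, DMF) forms a silyloxy-allylnickel species from the enone, couples it with the vinyl halide and should give the triethylsilyl enol ether 12 directly, without an organometallic nucleophile; it makes no new compound (F0).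

Step 4. The α-substituted enal may condense only slowly with the secondary ammonium salt, and the product aldehyde may begin to cyclise under the achiral amine, which would feed racemic 9 into the key step. The fallback replaces reduction by redox isomerisation; it sets out from 6 and returns at 8. Catalytic SeO2 with t-BuOOH in CH2Cl2 should stop at the (E)-allylic alcohol 4-[(3E)-5-hydroxy-4-methylpent-3-en-1-yl]-4-methylcyclohexa-2,5-dien-1-one F4. A metal-hydride isomerisation catalyst (H2-activated [Ir(cod)(PCy3)(py)]PF6, THF, rt) should then convert the primary allylic alcohol into aldehyde 8 by a 1,3-hydride shift and tautomerisation, with no amine and no external reductant present.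

Further compounds
F1 | step 5 | racemic (1S*,4aR*,8aS*)-1,4a-dimethyl-7-oxo-1,2,3,4,4a,7,8,8a-octahydronaphthalene-1-carbaldehyde | O=C1C[C@H]2[C@](C)(CCC[C@]2(C)C=O)C=C1.O=C1C[C@@H]2[C@@](C)(CCC[C@@]2(C)C=O)C=C1
F2 | step 5 | racemic (1S*,4aR*,8aS*)-1,4a-dimethyl-7-oxo-1,2,3,4,4a,7,8,8a-octahydronaphthalene-1-carboxylic acid | O=C1C[C@H]2[C@](C)(CCC[C@]2(C)C(=O)O)C=C1.O=C1C[C@@H]2[C@@](C)(CCC[C@@]2(C)C(=O)O)C=C1
F3 | step 5 | 1-phenylethylammonium (1S,4aR,8aS)-1,4a-dimethyl-7-oxo-1,2,3,4,4a,7,8,8a-octahydronaphthalene-1-carboxylate (amine stereochemistry not shown) | O=C1C[C@H]2[C@](C)(CCC[C@]2(C)C(=O)[O-])C=C1.CC([NH3+])c1ccccc1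
F0 | step 7 | none | none
F4 | step 4 | 4-[(3E)-5-hydroxy-4-methylpent-3-en-1-yl]-4-methylcyclohexa-2,5-dien-1-one | OC/C(C)=C/CCC1(C)C=CC(=O)C=C1
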